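**Retrosynthetic overview**
1. Feature: the strategy rests on the CH2CO2Me arm on furan C2. Moving one of its hydrogens to C5 turns the furan ring (O1, C2 to C5) into its non-aromatic tautomer, a 5-hexadecyl-2-(methoxycarbonylmethylene)-2,5-dihydrofuran. The only unsubstituted ring bond of that tautomer is the C3=C4 alkene.
2. C3=C4 is disconnected by ring-closing metathesis. This opens the ring to an acyclic 3-alkoxypenta-2,4-dienoate that already holds O1, C2 and C5 and ends in two vinyl groups.
3. O1-C2 is disconnected by oxa-Michael addition into racemic nonadec-1-en-3-ol (hexadecyl Grignard reagent plus acrolein) and methyl pent-4-en-2-ynoate (Sonogashira coupling of methyl propiolate with vinyl bromide).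
4. Ring order: there is one ring. O1-C2 is set in the open chain, the five-membered oxacycle is closed at C3-C4, and a redox-neutral proton shift makes it aromatic at the end.

Key step: step 5

Remark: the target has no stereocentre, so the carbinol carbon is carried as a racemate. The enol ether is drawn E, the geometry expected from the phosphine-catalysed addition. Both elements vanish in the last step.

**Step 1**
Reactants: 1 1-bromohexadecane
Product: 2 hexadecylmagnesium bromide (kept as a titrated THF solution and used as such)
Conditions: Mg (1.2 equiv), I2 (cat.), THF, rt to 50 °C, slow addition of 1
Reagents that add atoms: magnesium, [Mg]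
Why: Grignard reagent formation by insertion of magnesium metal into a primary C-Br bond, with slow addition of the bromide to keep Wurtz-type coupling low.

**Step 2**
Reactants: 2 hexadecylmagnesium bromide; 3 acrolein
Product: 4 nonadec-1-en-3-ol (racemic)
Conditions: 3 (1.2 equiv, freshly distilled), THF, −78 to 0 °C; then sat. aq NH4Cl
Reagents that add atoms: none
Why: Grignard 1,2-addition, in which the hard alkylmagnesium reagent attacks the aldehyde carbonyl of acrolein at low temperature in preference to the conjugate position, and the new carbinol stereocentre is left racemic on purpose because it ends as sp2 C5 of the furan.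

**Step 3**
Reactants: 5 methyl propiolate; 6 vinyl bromide
Product: 7 methyl pent-4-en-2-ynoate
Conditions: PdCl2(PPh3)2 (3 mol %), CuI (6 mol %), K2CO3 (2 equiv), 6 (1 M in THF, 2 equiv), THF, sealed flask, 45 °C, slow addition of 5; product kept cold over a trace of BHT
Reagents that add atoms: none
Why: Sonogashira coupling, in which zerovalent palladium formed in situ inserts into the vinylic C-Br bond, the copper acetylide of 5 transmetalates and reductive elimination forms the sp2-sp bond, while the insoluble carbonate replaces the usual amine, which would add to the propiolate in an aza-Michael sense.

**Step 4**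
Reactants: 4 nonadec-1-en-3-ol (racemic); 7 methyl pent-4-en-2-ynoate
Product: 8 methyl (2E)-3-(nonadec-1-en-3-yloxy)penta-2,4-dienoate (racemic)
Conditions: PMe3 (15 mol %, 1 M in THF), 7 (1.5 equiv), CH2Cl2, 0 °C to rt
Reagents that add atoms: none
Why: Phosphine-catalysed oxa-Michael addition to a beta-substituted alkynoate, in which PMe3 adds reversibly to the ynoate, the zwitterion deprotonates 4, the alkoxide attacks alkyne carbon C3 (the 1,4-position, which leads straight to an ester-stabilised allenolate) rather than the vinyl terminus, and protonation should leave the E enol ether with oxygen anti to the ester, the carbinol centre staying untouched and racemic.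

**Step 5**
Reactants: 8 methyl (2E)-3-(nonadec-1-en-3-yloxy)penta-2,4-dienoate (racemic)
Product: 9 methyl (2E)-2-(5-hexadecylfuran-2(5H)-ylidene)acetate (racemic)
Conditions: second-generation Hoveyda-Grubbs catalyst RuCl2(SIMes)(=CH-C6H4-2-OiPr) (5 mol %), 1,4-benzoquinone (10 mol %), degassed CH2Cl2 (0.005 M), 35 °C, Ar sparge
Reagents that add atoms: none
Why: Proposed new method: the ruthenium benzylidene should first exchange with the isolated, more electron-rich allylic-ether vinyl group of 8, and the resulting alkylidene then adds across the terminal CH=CH2 of the 2-alkoxydiene through a ruthenacyclobutane whose cycloreversion forms the C3=C4 bond and passes on Ru=CH2, with ethylene leaving the solution and making the closure irreversible. The closest known reaction types are the ring-closing metathesis of diallyl ethers and of bis-allylic acetals to 2,5-dihydrofurans and diene-ene ring-closing metathesis at the terminal alkene of a conjugated diene, and what is untested is a beta-alkoxy dienoate as the diene partner, which leaves the enoate alkene exocyclic. The only ring, the five-membered oxacycle O1-C2-C3-C4-C5, closes by intramolecular alkylidene transfer between two monosubstituted alkenes held three atoms apart across O1, so the new endocyclic alkene can only be cis. No stereocentre is created, since C5 is carried over from racemic 4 and the E geometry of the exocyclic alkene is untouched because that bond takes no part. The step needs chemoselectivity for the two vinyl groups over the trisubstituted push-pull C=C, secured by the steric and electronic deactivation of that bond and by the strain of the four-membered oxete that closure there would give, and it needs selectivity over intermolecular metathesis, secured by high dilution. It also needs the [3,3] shift of the allyl vinyl ether to stay silent, which the acceptor on the enol ether terminus and a bath below 40 °C should ensure.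

**Step 6**
Reactants: 9 methyl (2E)-2-(5-hexadecylfuran-2(5H)-ylidene)acetate (racemic)
Product: 10 methyl 2-(5-hexadecylfuran-2-yl)acetate
Conditions: DBU (20 mol %), CH2Cl2, rt
Reagents that add atoms: none
Why: Base-mediated prototropic aromatisation, the same 2-alkylidene-2,5-dihydrofuran to furan shift that ends enynol cycloisomerisations and carbonylative enynol cyclisations, in which DBU removes the C5 hydrogen (allylic, alpha to O1 and vinylogous to the ester), the anion is the enolate of the furylacetate, and reprotonation at the exocyclic carbon is driven by the gain of furan aromaticity and erases both the C5 stereocentre and the alkene geometry.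

**Compound list**
1 | 1-bromohexadecane | CCCCCCCCCCCCCCCCBr | starting material
2 | hexadecylmagnesium bromide | CCCCCCCCCCCCCCCC[Mg]Br | intermediate
3 | acrolein | C=CC=O | starting material
4 | nonadec-1-en-3-ol (racemic) | CCCCCCCCCCCCCCCCC(O)C=C | intermediate
5 | methyl propiolate | C#CC(=O)OC | starting material
6 | vinyl bromide | C=CBr | starting material
7 | methyl pent-4-en-2-ynoate | C=CC#CC(=O)OC | intermediate
8 | methyl (2E)-3-(nonadec-1-en-3-yloxy)penta-2,4-dienoate (racemic) | CCCCCCCCCCCCCCCCC(C=C)O/C(C=C)=C/C(=O)OC | intermediate
9 | methyl (2E)-2-(5-hexadecylfuran-2(5H)-ylidene)acetate (racemic) | CCCCCCCCCCCCCCCCC1C=C/C(=C\C(=O)OC)O1 | intermediate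
10 | methyl 2-(5-hexadecylfuran-2-yl)acetate | CCCCCCCCCCCCCCCCc1ccc(CC(=O)OC)o1 | target

**Total step count:** 6
**Longest linear sequence:** 5 steps (steps 1, 2, 4, 5 and 6, starting from 1). The ester half joins after one step (step 3).

**Steps most likely to fail**

**Step 5 (ring-closing metathesis of the beta-alkoxy dienoate).**
- What may go wrong: the catalyst may be drained by loading on the diene terminus, where the ester carbonyl, held cis to that carbon in the E isomer, can chelate ruthenium.
- Ruthenium hydrides may also shift the allylic-ether alkene before closure, or intermolecular metathesis may outrun cyclisation.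
- The fallback uses known chemistry: cross-metathesis of an allylic alcohol with an enone, followed by acid-induced cyclodehydration to a 2,5-disubstituted furan. It sets out from 4, with 3 as the source of the partner, and comes back to the route at 10.
- The lithium enolate of methyl acetate (LiN(iPr)2, THF, −78 °C) is added to 3 and quenched with aq NH4Cl to give methyl 3-hydroxypent-4-enoate F1.
- Jones oxidation (CrO3, H2SO4, acetone, 0 °C) should give methyl 3-oxopent-4-enoate F2.
- Cross-metathesis of 4 with F2 (second-generation Hoveyda-Grubbs catalyst, CH2Cl2, 40 °C) should give methyl (4E)-6-hydroxy-3-oxodocos-4-enoate F3.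
- PPTS in warm toluene should then isomerise the alkene, close the hemiketal and expel water to give 10.
- C3=C4 is still made by metathesis, but the ring is closed afterwards at O1-C2.

**Step 4 (oxa-Michael addition to the enynoate).**
- What may go wrong: the phosphine or the alkoxide may attack the unsubstituted vinyl terminus in the 1,6-mode, and the enynoate may polymerise anionically faster than the hindered secondary alcohol adds.
- The fallback sets out from 5 and 4 and comes back at 9. It caps the diene terminus with a group that the metathesis later sheds.
- 1-Bromo-2-methylprop-1-ene is coupled with 5 under the conditions of step 3 to give methyl 5-methylhex-4-en-2-ynoate F4. Its gem-dimethyl terminus blocks 1,6-attack and lowers both volatility and polymerisability.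
- PMe3-catalysed addition of 4 should give methyl (2E)-5-methyl-3-(nonadec-1-en-3-yloxy)hexa-2,4-dienoate F5.
- Ring closure under the conditions of step 5 then releases 2-methylpropene instead of ethylene and delivers 9.
- The catalyst can now load only on the allylic-ether vinyl group.

**Step 3 (Sonogashira coupling).**
- What may go wrong: base-induced oligomerisation of the propiolate, oxidative Glaser-type homocoupling of the copper acetylide, and loss or polymerisation of the small, volatile enynoate during isolation.
- The fallback sets out from 5 and 6 and comes back at 7. It replaces the base and copper manifold by a neutral Stille coupling of an alkynylstannane with a vinyl halide.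
- 5 is stannylated with Bu3SnOMe (neat, rt, methanol removed under vacuum) to give methyl 3-(tributylstannyl)prop-2-ynoate F6.
- F6 is coupled with 6 (Pd(PPh3)4, THF, sealed flask, 50 °C) to give 7, which is taken into step 4 as a solution.

**Further compounds**
F1 | step 5 | methyl 3-hydroxypent-4-enoate (racemic) | C=CC(O)CC(=O)OC
F2 | step 5 | methyl 3-oxopent-4-enoate | C=CC(=O)CC(=O)OC
F3 | step 5 | methyl (4E)-6-hydroxy-3-oxodocos-4-enoate (racemic) | CCCCCCCCCCCCCCCCC(O)/C=C/C(=O)CC(=O)OC
F4 | step 4 | methyl 5-methylhex-4-en-2-ynoate | CC(C)=CC#CC(=O)OC
F5 | step 4 | methyl (2E)-5-methyl-3-(nonadec-1-en-3-yloxy)hexa-2,4-dienoate (racemic) | CCCCCCCCCCCCCCCCC(C=C)O/C(C=C(C)C)=C/C(=O)OC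
F6 | step 3 | methyl 3-(tributylstannyl)prop-2-ynoate | CCCC[Sn](CCCC)(CCCC)C#CC(=O)OC
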